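The isoflavone is cut through ring C at O1–C8a, C4–C4a and O1–C2. On ring A, O1 and the C4 carbonyl are ortho neighbours and the C5 methoxy group flanks C4a, which is the pattern left when a 3-methoxy aryne inserts into the acyl C–O bond of a carboxylic acid. One fluoride-triggered operation therefore joins a ring A ortho-silyl aryl triflate to a 2-aryl-3-methoxyacrylic acid that already carries the finished dimethylchromene (ring B), forms the ortho-acyl phenoxide and closes the pyranone by addition–elimination at the methoxy-bearing carbon. Both free phenols travel as MOM ethers and are released together in the last step.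

Key step: step 12

Assumption (chemistry): the geometry of the methoxyacrylate double bond is lost in the ring closure, so the E isomer is carried only because the cross-coupling delivers it. Compounds 1, 9, 10 and 18 are taken as commercial. Bromine, not a directed metalation, fixes the position of silicon on ring A.

Step 1
Reactants: 1 3-bromo-4-hydroxy-5-methoxybenzaldehyde (5-bromovanillin)
Product: 3 2-bromo-6-methoxybenzene-1,4-diol, via aryl formate 2 (not isolated)
Conditions: 30% H2O2, 1 M NaOH, THF, 0 °C to rt, argon; then Na2S2O4, HCl to pH 3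
Reagents that add atoms: hydrogen peroxide, OO
Why: Dakin oxidation: hydroperoxide adds to the aldehyde, the electron-rich para-hydroxyaryl group migrates to oxygen and formate 2 is hydrolysed in the basic medium, so the new hydroxyl stands exactly where the formyl group was.

Step 2
Reactants: 3 2-bromo-6-methoxybenzene-1,4-diol
Product: 7 4-hydroxy-2-methoxy-6-(trimethylsilyl)phenyl trifluoromethanesulfonate, via bis-silyl ether 4 (not isolated), via lithium phenolate 5 (not isolated), via silyloxy triflate 6 (not isolated)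
Conditions: HMDS, THF, 70 °C, evaporate; n-BuLi, THF, −100 to −78 °C; PhNTf2, −78 °C to rt; 1 M HCl, THF/MeOH, 0 °C
Reagents that add atoms: hexamethyldisilazane, C[Si](C)(C)N[Si](C)(C)C; N-phenylbis(trifluoromethanesulfonimide), O=S(=O)(N(c1ccccc1)S(=O)(=O)C(F)(F)F)C(F)(F)F
Why: Retro-Brook (1,3 O-to-C silyl shift) route to ortho-silyl aryl triflates: bromine–lithium exchange at −100 °C outruns attack at silicon, the aryllithium takes SiMe3 from the neighbouring oxygen, hindered phenolate 5 is trapped by PhNTf2 (which ignores silyl ethers), and cold dilute acid removes only the remote O–SiMe3 group because the C–Si bond is meta to both donor oxygens and ortho to the triflate.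

Step 3
Reactants: 7 4-hydroxy-2-methoxy-6-(trimethylsilyl)phenyl trifluoromethanesulfonate
Product: 8 2-methoxy-4-(methoxymethoxy)-6-(trimethylsilyl)phenyl trifluoromethanesulfonate
Conditions: MOMCl, DIPEA, CH2Cl2, 0 °C to rt
Reagents that add atoms: chloromethyl methyl ether, COCCl
Why: MOM protection (O-alkylation of the only free phenol with an amine base); neither fluoride nor a strong nucleophile is present, so the silyl and triflate groups are left alone.

Step 4
Reactants: 9 5-bromo-2-hydroxybenzaldehyde; 10 3-chloro-3-methylbut-1-yne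
Product: 11 5-bromo-2-[(2-methylbut-3-yn-2-yl)oxy]benzaldehyde
Conditions: DBU, CuCl2·2H2O (cat.), MeCN, 0 °C to rt
Reagents that add atoms: none
Why: Copper-catalysed O-propargylation of a phenol with a tertiary propargylic chloride (a copper acetylide ionises to an allenylidene-type electrophile that the phenoxide captures); it tolerates electron-poor phenols and leaves the aldehyde untouched.

Step 5
Reactants: 11 5-bromo-2-[(2-methylbut-3-yn-2-yl)oxy]benzaldehyde
Product: 13 5-bromo-2-[(2-methylbut-3-yn-2-yl)oxy]phenol, via aryl formate 12 (not isolated)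
Conditions: mCPBA, CH2Cl2, rt; then K2CO3 (cat.), MeOH, rt
Reagents that add atoms: 3-chloroperoxybenzoic acid, OOC(=O)c1cccc(Cl)c1
Why: Baeyer–Villiger oxidation of an ortho-alkoxybenzaldehyde: the oxygen-substituted aryl group migrates in preference to hydride, catalytic carbonate in methanol cleaves formate 12, and a terminal alkyne is inert to the peracid at room temperature.

Step 6
Reactants: 13 5-bromo-2-[(2-methylbut-3-yn-2-yl)oxy]phenol
Product: 14 4-bromo-2-(methoxymethoxy)-1-[(2-methylbut-3-yn-2-yl)oxy]benzene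
Conditions: MOMCl, DIPEA, CH2Cl2, 0 °C to rt
Reagents that add atoms: chloromethyl methyl ether, COCCl
Why: MOM protection of the free phenol under mild amine-base conditions that do not touch the aryl bromide or the propargyl ether.

Step 7
Reactants: 14 4-bromo-2-(methoxymethoxy)-1-[(2-methylbut-3-yn-2-yl)oxy]benzene
Product: 16 6-bromo-8-(methoxymethoxy)-2,2-dimethyl-2H-chromene, via allenyl phenol 15 (not isolated)
Conditions: PhNEt2, 180 °C
Reagents that add atoms: none
Why: Aromatic propargyl Claisen rearrangement: [3,3] shift to the only free ortho carbon and enolisation give allenyl phenol 15, which closes to the 2,2-dimethylchromene by 1,5-hydrogen shift and 6π oxa-electrocyclisation; MOM ether and aryl bromide are thermally stable in the neutral amine solvent.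

Step 8
Reactants: 16 6-bromo-8-(methoxymethoxy)-2,2-dimethyl-2H-chromene
Product: 17 2-[8-(methoxymethoxy)-2,2-dimethyl-2H-chromen-6-yl]-4,4,5,5-tetramethyl-1,3,2-dioxaborolane
Conditions: B2pin2, PdCl2(dppf), KOAc, dioxane, 90 °C
Reagents that add atoms: bis(pinacolato)diboron, CC1(C)OB(OC1(C)C)B1OC(C)(C)C(C)(C)O1
Why: Miyaura borylation of an aryl bromide (oxidative addition, acetate-assisted transmetalation with the diboron, reductive elimination); the chromene alkene and the MOM acetal are spectators.

Step 9
Reactants: 18 methyl (E)-3-methoxyacrylate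
Product: 20 methyl (Z)-2-iodo-3-methoxyacrylate, via iodo acetate adduct 19 (not isolated)
Conditions: NIS, AcOH, CH2Cl2, rt; then Et3N, rt
Reagents that add atoms: N-iodosuccinimide, O=C1CCC(=O)N1I
Why: Iodo-acetoxylation of the electron-rich enol ether double bond gives adduct 19, and amine-induced E1cB loss of acetic acid should restore the alkene with iodine on the α-carbon and cis to methoxy (Z).

Step 10
Reactants: 17 2-[8-(methoxymethoxy)-2,2-dimethyl-2H-chromen-6-yl]-4,4,5,5-tetramethyl-1,3,2-dioxaborolane; 20 methyl (Z)-2-iodo-3-methoxyacrylate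
Product: 21 methyl (E)-3-methoxy-2-[8-(methoxymethoxy)-2,2-dimethyl-2H-chromen-6-yl]acrylate
Conditions: Pd(PPh3)4, K3PO4, dioxane/H2O, 80 °C
Reagents that add atoms: none
Why: Suzuki–Miyaura coupling of an aryl boronate with an α-iodoacrylate proceeds with retention at the alkene, so the aryl group takes the place of iodine and the E ester should result.

Step 11
Reactants: 21 methyl (E)-3-methoxy-2-[8-(methoxymethoxy)-2,2-dimethyl-2H-chromen-6-yl]acrylate
Product: 22 (E)-3-methoxy-2-[8-(methoxymethoxy)-2,2-dimethyl-2H-chromen-6-yl]acrylic acid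
Conditions: LiOH, THF/MeOH/H2O, 40 °C; then 1 M HCl to pH 4, 0 °C
Reagents that add atoms: lithium hydroxide, [Li+].[OH-]
Why: Saponification (acyl–oxygen cleavage by hydroxide); once the carboxylate has formed the β-carbon is no longer electrophilic, and the MOM acetal and the enol ether survive base and a brief cold acidification.

Step 12
Reactants: 8 2-methoxy-4-(methoxymethoxy)-6-(trimethylsilyl)phenyl trifluoromethanesulfonate; 22 (E)-3-methoxy-2-[8-(methoxymethoxy)-2,2-dimethyl-2H-chromen-6-yl]acrylic acid
Product: 25 5-methoxy-7-(methoxymethoxy)-3-[8-(methoxymethoxy)-2,2-dimethyl-2H-chromen-6-yl]-4H-chromen-4-one, via aryne 23 (not isolated), via hydroxyaryl ketone 24 (not isolated)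
Conditions: CsF (4 equiv), 8 (1.5 equiv), THF, 125 °C, sealed tube
Reagents that add atoms: none
Why: Fluoride attacks silicon in 8 and triflate leaves, giving aryne 23; the cesium carboxylate of 22 adds through oxygen to the aryne carbon that carried silicon (meta to methoxy, the future C8a), so the aryl anion is born at the future C4a beside OMe. That anion attacks its own ester carbonyl through a four-membered transition state and the acyl C–O bond breaks, a net insertion (anionic Fries-type acyl shift) that forms C4–C4a and leaves ortho-acyl phenoxide 24. Ring C then closes by 6-endo-trig oxa-Michael addition of the phenoxide to the methoxy-bearing carbon followed by E1cB loss of methoxide (O1–C2), which also erases the alkene geometry. The closest known reaction type is the insertion of arynes from 2-(trimethylsilyl)aryl triflates into the C–O bond of carboxylic acids to give ortho-hydroxyaryl ketones, run on in the same pot to chromanones, flavones and xanthones. No stereocenter is formed; the selectivity needed is the regiochemistry of aryne capture, secured by the inductive pull of the methoxy group next to the aryne (the negative charge develops beside OMe), and attack through oxygen is assured because 22 has no acidic C–H.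

Step 13
Reactants: 25 5-methoxy-7-(methoxymethoxy)-3-[8-(methoxymethoxy)-2,2-dimethyl-2H-chromen-6-yl]-4H-chromen-4-one
Product: 26 glycyrrhizaisoflavone B, 7-hydroxy-3-(8-hydroxy-2,2-dimethyl-2H-chromen-6-yl)-5-methoxy-4H-chromen-4-one
Conditions: 3 M HCl, MeOH/THF, 45 °C
Reagents that add atoms: none
Why: Acid-catalysed transacetalisation of both aryl MOM ethers to dimethoxymethane in methanol; the C5 methyl ether is inert and a 2,2-dimethylchromene tolerates dilute HCl at mild temperature.

Compound list
1 | 3-bromo-4-hydroxy-5-methoxybenzaldehyde (5-bromovanillin) | COc1cc(C=O)cc(Br)c1O | starting material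
2 | 3-bromo-4-hydroxy-5-methoxyphenyl formate | COc1cc(OC=O)cc(Br)c1O | intermediate (not isolated)
3 | 2-bromo-6-methoxybenzene-1,4-diol | COc1cc(O)cc(Br)c1O | intermediate
4 | 1-bromo-3-methoxy-2,5-bis[(trimethylsilyl)oxy]benzene | COc1cc(O[Si](C)(C)C)cc(Br)c1O[Si](C)(C)C | intermediate (not isolated)
5 | lithium 2-methoxy-6-(trimethylsilyl)-4-[(trimethylsilyl)oxy]phenolate | COc1cc(O[Si](C)(C)C)cc([Si](C)(C)C)c1[O-].[Li+] | intermediate (not isolated)
6 | 2-methoxy-6-(trimethylsilyl)-4-[(trimethylsilyl)oxy]phenyl trifluoromethanesulfonate | COc1cc(O[Si](C)(C)C)cc([Si](C)(C)C)c1OS(=O)(=O)C(F)(F)F | intermediate (not isolated)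
7 | 4-hydroxy-2-methoxy-6-(trimethylsilyl)phenyl trifluoromethanesulfonate | COc1cc(O)cc([Si](C)(C)C)c1OS(=O)(=O)C(F)(F)F | intermediate
8 | 2-methoxy-4-(methoxymethoxy)-6-(trimethylsilyl)phenyl trifluoromethanesulfonate | COc1cc(OCOC)cc([Si](C)(C)C)c1OS(=O)(=O)C(F)(F)F | intermediate
9 | 5-bromo-2-hydroxybenzaldehyde | O=Cc1cc(Br)ccc1O | starting material
10 | 3-chloro-3-methylbut-1-yne | CC(C)(Cl)C#C | starting material
11 | 5-bromo-2-[(2-methylbut-3-yn-2-yl)oxy]benzaldehyde | O=Cc1cc(Br)ccc1OC(C)(C)C#C | intermediate
12 | 5-bromo-2-[(2-methylbut-3-yn-2-yl)oxy]phenyl formate | O=COc1cc(Br)ccc1OC(C)(C)C#C | intermediate (not isolated)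
13 | 5-bromo-2-[(2-methylbut-3-yn-2-yl)oxy]phenol | Oc1cc(Br)ccc1OC(C)(C)C#C | intermediate
14 | 4-bromo-2-(methoxymethoxy)-1-[(2-methylbut-3-yn-2-yl)oxy]benzene | COCOc1cc(Br)ccc1OC(C)(C)C#C | intermediate
15 | 4-bromo-2-(methoxymethoxy)-6-(3-methylbuta-1,2-dien-1-yl)phenol | COCOc1cc(Br)cc(C=C=C(C)C)c1O | intermediate (not isolated)
16 | 6-bromo-8-(methoxymethoxy)-2,2-dimethyl-2H-chromene | COCOc1cc(Br)cc2C=CC(C)(C)Oc12 | intermediate
17 | 2-[8-(methoxymethoxy)-2,2-dimethyl-2H-chromen-6-yl]-4,4,5,5-tetramethyl-1,3,2-dioxaborolane | COCOc1cc(B3OC(C)(C)C(C)(C)O3)cc2C=CC(C)(C)Oc12 | intermediate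
18 | methyl (E)-3-methoxyacrylate | CO/C=C/C(=O)OC | starting material
19 | methyl 3-acetoxy-2-iodo-3-methoxypropanoate (mixture of diastereomers) | COC(OC(C)=O)C(I)C(=O)OC | intermediate (not isolated)
20 | methyl (Z)-2-iodo-3-methoxyacrylate | CO/C=C(\I)C(=O)OC | intermediate
21 | methyl (E)-3-methoxy-2-[8-(methoxymethoxy)-2,2-dimethyl-2H-chromen-6-yl]acrylate | CO/C=C(/C(=O)OC)c1cc(OCOC)c2OC(C)(C)C=Cc2c1 | intermediate
22 | (E)-3-methoxy-2-[8-(methoxymethoxy)-2,2-dimethyl-2H-chromen-6-yl]acrylic acid | CO/C=C(/C(=O)O)c1cc(OCOC)c2OC(C)(C)C=Cc2c1 | intermediate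
23 | 3-methoxy-5-(methoxymethoxy)benzyne (1,2-didehydro-3-methoxy-5-(methoxymethoxy)benzene) | COC1=CC(OCOC)=CC#C1 | intermediate (not isolated)
24 | (E)-1-[2-hydroxy-6-methoxy-4-(methoxymethoxy)phenyl]-3-methoxy-2-[8-(methoxymethoxy)-2,2-dimethyl-2H-chromen-6-yl]prop-2-en-1-one (as its phenoxide) | CO/C=C(/C(=O)c1c(O)cc(OCOC)cc1OC)c1cc(OCOC)c2OC(C)(C)C=Cc2c1 | intermediate (not isolated)
25 | 5-methoxy-7-(methoxymethoxy)-3-[8-(methoxymethoxy)-2,2-dimethyl-2H-chromen-6-yl]-4H-chromen-4-one | COc1cc(OCOC)cc2occ(-c3cc(OCOC)c4c(c3)C=CC(C)(C)O4)c(=O)c12 | intermediate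
26 | glycyrrhizaisoflavone B | COc1cc(O)cc2occ(-c3cc(O)c4c(c3)C=CC(C)(C)O4)c(=O)c12 | target

Total step count: 13. Longest linear sequence: 9 steps (steps 4, 5, 6, 7, 8, 10, 11, 12, 13 from compound 9). Ring A precursor 8 takes 3 steps and iodide 20 takes 1.

Steps most likely to fail

1. Step 12. The aryl anion may be protonated before it can attack the electron-rich (vinylogous carbonate) ester carbonyl, so the sequence would stop at simple O-arylation. The aryne may also be used up by released methoxide or by the chromene double bond. The fallback sets out from boronate 17 and comes back at 25, building ring C first and joining ring B by cross-coupling. Commercial 1-(2,4-dihydroxy-6-methoxyphenyl)ethan-1-one F1 would be protected at its non-chelated hydroxyl (MOMCl, K2CO3, acetone) to give 1-[2-hydroxy-6-methoxy-4-(methoxymethoxy)phenyl]ethan-1-one F2. Condensation with DMF dimethyl acetal should give (E)-3-(dimethylamino)-1-[2-hydroxy-6-methoxy-4-(methoxymethoxy)phenyl]prop-2-en-1-one F3. Iodine and pyridine in CHCl3 would cyclise it to 3-iodo-5-methoxy-7-(methoxymethoxy)-4H-chromen-4-one F4. Suzuki–Miyaura coupling of F4 with 17 (PdCl2(dppf), Na2CO3, DME/H2O, 80 °C) should then give 25.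

2. Step 2. Butyllithium may attack the remote O–Si bond, or silyl groups may scramble between the two oxygens before triflation, so that triflate ends on the wrong oxygen or on both. The fallback sets out from 1 and comes back at 8, installing the MOM group before any silyl migration.
   - Silylation (TBSCl, imidazole, DMF) would give 3-bromo-4-[(tert-butyldimethylsilyl)oxy]-5-methoxybenzaldehyde F5.
   - Baeyer–Villiger oxidation (mCPBA, CH2Cl2) would give 3-bromo-4-[(tert-butyldimethylsilyl)oxy]-5-methoxyphenyl formate F6, and brief methanolysis (NaHCO3, MeOH) would give 3-bromo-4-[(tert-butyldimethylsilyl)oxy]-5-methoxyphenol F7.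
   - MOMCl/DIPEA would give [2-bromo-6-methoxy-4-(methoxymethoxy)phenoxy](tert-butyl)dimethylsilane F8, and TBAF would free 2-bromo-6-methoxy-4-(methoxymethoxy)phenol F9.
   - The standard one-pot sequence on this mono-phenol follows: HMDS to [2-bromo-6-methoxy-4-(methoxymethoxy)phenoxy]trimethylsilane F10, n-BuLi at −100 °C to lithium 2-methoxy-4-(methoxymethoxy)-6-(trimethylsilyl)phenolate F11, and Tf2O to 8.

3. Step 10. Protodeboronation of the electron-rich boronate and base-induced decomposition of the iodoacrylate may outrun transmetalation. The fallback sets out from bromide 16 and comes back at 21, building the acrylate on an aryl glyoxylate. Bromine–lithium exchange (n-BuLi, THF, −78 °C) would give [8-(methoxymethoxy)-2,2-dimethyl-2H-chromen-6-yl]lithium F12. Inverse addition to dimethyl oxalate should give methyl 2-[8-(methoxymethoxy)-2,2-dimethyl-2H-chromen-6-yl]-2-oxoacetate F13. Wittig methoxymethylenation (Ph3PCH2OMe chloride, KOtBu, THF, 0 °C) should give 21 together with methyl (Z)-3-methoxy-2-[8-(methoxymethoxy)-2,2-dimethyl-2H-chromen-6-yl]acrylate F14, which would be removed by chromatography.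

Further compounds
F1 | step 12 | 1-(2,4-dihydroxy-6-methoxyphenyl)ethan-1-one | COc1cc(O)cc(O)c1C(C)=O
F2 | step 12 | 1-[2-hydroxy-6-methoxy-4-(methoxymethoxy)phenyl]ethan-1-one | COCOc1cc(O)c(C(C)=O)c(OC)c1
F3 | step 12 | (E)-3-(dimethylamino)-1-[2-hydroxy-6-methoxy-4-(methoxymethoxy)phenyl]prop-2-en-1-one | CN(C)/C=C/C(=O)c1c(O)cc(OCOC)cc1OC
F4 | step 12 | 3-iodo-5-methoxy-7-(methoxymethoxy)-4H-chromen-4-one | COCOc1cc(OC)c2c(c1)occ(I)c2=O
F5 | step 2 | 3-bromo-4-[(tert-butyldimethylsilyl)oxy]-5-methoxybenzaldehyde | COc1cc(C=O)cc(Br)c1O[Si](C)(C)C(C)(C)C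
F6 | step 2 | 3-bromo-4-[(tert-butyldimethylsilyl)oxy]-5-methoxyphenyl formate | COc1cc(OC=O)cc(Br)c1O[Si](C)(C)C(C)(C)C
F7 | step 2 | 3-bromo-4-[(tert-butyldimethylsilyl)oxy]-5-methoxyphenol | COc1cc(O)cc(Br)c1O[Si](C)(C)C(C)(C)C
F8 | step 2 | [2-bromo-6-methoxy-4-(methoxymethoxy)phenoxy](tert-butyl)dimethylsilane | COCOc1cc(OC)c(O[Si](C)(C)C(C)(C)C)c(Br)c1
F9 | step 2 | 2-bromo-6-methoxy-4-(methoxymethoxy)phenol | COCOc1cc(OC)c(O)c(Br)c1
F10 | step 2 | [2-bromo-6-methoxy-4-(methoxymethoxy)phenoxy]trimethylsilane | COCOc1cc(OC)c(O[Si](C)(C)C)c(Br)c1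
F11 | step 2 | lithium 2-methoxy-4-(methoxymethoxy)-6-(trimethylsilyl)phenolate | COCOc1cc(OC)c([O-])c([Si](C)(C)C)c1.[Li+]
F12 | step 10 | [8-(methoxymethoxy)-2,2-dimethyl-2H-chromen-6-yl]lithium | [Li]c1cc(OCOC)c2OC(C)(C)C=Cc2c1
F13 | step 10 | methyl 2-[8-(methoxymethoxy)-2,2-dimethyl-2H-chromen-6-yl]-2-oxoacetate | COCOc1cc(C(=O)C(=O)OC)cc2C=CC(C)(C)Oc12
F14 | step 10 | methyl (Z)-3-methoxy-2-[8-(methoxymethoxy)-2,2-dimethyl-2H-chromen-6-yl]acrylate | CO/C=C(\C(=O)OC)c1cc(OCOC)c2OC(C)(C)C=Cc2c1
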